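## The problem

Target 22 is the ether formed between O4 of 4-hydroxy-5-methylcoumarin and a monocyclic C15 terpenoid alcohol. The carbocycle (numbered as in diol 19) carries a secondary hydroxyl at C1 (S), a gem-dimethyl quaternary carbon C2, a methine C3 (R) bearing the side chain, and an exocyclic methylidene on C4. The side chain is two methylenes, an E-trisubstituted alkene and the allylic CH2–O. There are only two stereocentres, 1,3-cis across the quaternary carbon, and neither can be corrected by epimerisation. The carbinol is a β-hydroxy-α,α-dimethyl carbonyl retron, so it can be set first by an asymmetric aldol and then used to direct C3 through a chair-like ring closure. The methylidene isomerises into the ring under acid or prolonged exposure to metal hydrides. The allyl ether of the vinylogous acid is ionised by zerovalent palladium or acid, rearranges on heating and has a lactone open to strong nucleophiles, so the heterocycle must be attached after any palladium chemistry. The enabling feature is that the methylidene carbon C4 is bonded directly to the side-chain methine C3. That is the connectivity left when the internal carbon of a terminal alkyne bonds to an alkene carbon, so the C3–C4 ring bond can be made from an acyclic 1,7-enyne that already holds the carbinol and the quaternary carbon.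

## Retrosynthesis

**Ether bond (22 to 19 + 21).** The allylic CH2–O4 bond is cut last. This keeps the palladium-labile allyl vinylogous ester out of every earlier step and removes the whole heteroaromatic unit at once. The forward reaction (step 14) must alkylate 21 on O4, not on C3 or the lactone carbonyl oxygen, and must engage the primary allylic hydroxyl of 19 while leaving the hindered C1 hydroxyl untouched.

**Pyranone (21 to 20).** The O1–C2 and C2–C3 bonds are cut, so the C2 carbonyl is delivered as a carbonate ester to the methyl ketone and phenol of 20. This one-step annulation (step 13) is shorter than any route that builds the pyranone on the terpenoid.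

**Silyl groups (19 to 18).** Only two Si–O bonds are cut (step 12). The carbinol carries TBS and the allylic oxygen carries TBDPS; both fall to fluoride together. They differ because the sulfone synthesis needs the TBDPS ether to survive the acid that removes a primary TBS ether.

**Ring bond C3–C4 (18 to 17), the key cut.** Opening this bond gives the acyclic enyne 17, in which C4 and its methylidene become a terminal alkyne and C3 becomes an alkene carbon next to the quaternary centre. Cuts at C1–C2 or C2–C3 would have to form a bond to a quaternary carbon. Cuts at C4–C5 or C5–C6 would remove no stereocentre. The chosen cut removes the ring and the C3 stereocentre together and creates the methylidene directly. The forward step (step 11) must hydrometallate the alkyne in preference to two alkenes, close a six-membered ring onto a neopentyl alkene, and transfer the C1 configuration to C3.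

**Alkene of the enyne (17 to 7 + 15).** The C5=C6 double bond of 17 (chain numbering) is cut into the nine-carbon aldehyde 7 and the six-carbon sulfone 15. The carbonyl has to sit on the neopentyl carbon, because a neopentyl sulfone could not be made by substitution. The forward olefination (step 10) should be E-selective, although the geometry is erased when that carbon becomes a methylene in step 11.

**Carbinol fragment (7 to 5, 4, then 2 + 3; 2 from 1).** After oxidation-state and protecting-group adjustments, the C2–C3 bond of heptynoate 4 is cut in the aldol sense. This gives the achiral aldehyde 2 (from alkynol 1) and the tetrasubstituted ketene silyl acetal 3. The forward aldol (step 2) must set the single reagent-controlled stereocentre of the synthesis.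

**Sulfone fragment (15 to 14, 13, 12, 11, then 8).** The C–S bond is cut to the homoallylic alcohol 13. This is reached from 11 by exchanging which primary oxygen is protected (via 12). Alcohol 11 is cut at its two alkene substituents, the methyl group and the hydroxymethyl group, back to the terminal alkyne 8. A syn carbometallation (step 5) fixes the E geometry without any olefination.

## Roads not taken

**Alternative 1:** The carbinol C–O bond would be made by enzymatic oxygen insertion into a cyclobutanone. (1S,5S)-Verbenone A1 is photoisomerised to chrysanthenone A2. A flavin-dependent Baeyer–Villiger monooxygenase must then insert oxygen between the ketone carbon and the non-allylic bridgehead to give the bridged γ-lactone A3.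
- Merits: A3 holds the six-membered ring, the gem-dimethyl carbon and both stereocentres. The cis relationship is locked by the lactone bridge and the absolute configuration comes from a cheap terpene. In stereochemical certainty this is better than the chosen plan, which relies on 1,3-induction in step 11.
- Weak points: the allylic bridgehead has the higher intrinsic migratory aptitude, so the required regiochemistry rests entirely on the enzyme accepting a hindered unnatural bicycle. The photochemical 1,3-shift from A1 to A2 can pass through ring-opened intermediates that erode optical purity. A3 has its alkene inside the ring, so it must be moved to the exocyclic position against the thermodynamic bias. The lactone carbonyl is only the first carbon of the side chain, so the E-trisubstituted alkene must still be built by homologation.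
- Comparison: the chosen plan creates the methylidene exactly where it is needed, carries the complete side chain through the ring closure, and needs three steps from 18 to 22.

**Alternative 2:** Two ring bonds would be formed in a catalytic asymmetric Diels–Alder reaction. The gem-dimethyl terminus of 4-methylpenta-1,3-diene A4 joins the ester-bearing carbon of ethyl buta-2,3-dienoate A5, and the other diene terminus joins the central allene carbon, under a chiral oxazaborolidinium triflimide. The product is cycloadduct A6.
- Merits: the ring, the quaternary carbon, the methylidene and one stereocentre arise in one step from two simple achiral compounds. This is far shorter to the carbocycle than the ten steps that precede step 11.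
- Weak points: A4 has a cis methyl at its reacting terminus, so its s-cis conformer is disfavoured and it is prone to cationic oligomerisation with a strong Lewis acid. The bond formed joins a fully substituted carbon to a tertiary one. A6 has no oxygen on the ring, and the hydroxyl would have to be placed on the more hindered carbon of the ring alkene, cis to the ester, while the more accessible 1,1-disubstituted methylidene competes. The ester carbon is again only the first carbon of the side chain.
- Comparison: the chosen plan installs the carbinol first by a dependable aldol and uses it as the control element for the second stereocentre. It never has to differentiate two alkenes towards an oxidant.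

**Alternative 3:** The pyranone would be closed last on the terpenoid. The phenol of the silylated terpenyl 6-methylsalicylate A7 adds to the cumulated ylide A8 (Ph3P=C=C=O), and the resulting ester ylide olefinates the neighbouring ester carbonyl to give A9, the TBS ether of the target.
- Merits: the ether regiochemistry is unambiguous, because the alkoxy group is already on the carbon that becomes C4. The ambident reactivity of 21 is avoided and the conditions are neutral. In this respect it is better than step 14.
- Weak points: it does not address the carbocycle or its stereocentres, so the terpenoid alcohol still has to come from another strategy. It needs three operations in place of one. The ester carbonyl is flanked by two ortho substituents and needs heat to react with a stabilised ylide, and that heat invites Claisen rearrangement of the allyl ether product.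
- Comparison: the chosen plan offers a one-step coupling with a heterocycle made in one step from 20. This ring closure is kept as the fallback for step 14.

Key step: step 11

Assumption 1: tert-butyl(but-3-yn-1-yloxy)dimethylsilane 8 is taken as a purchased compound; it is the TBS ether of but-3-yn-1-ol.

Assumption 2: the D-valine-derived borane promoter is assigned from its facial preference with unbranched aliphatic aldehydes, as recalled from precedent and not verified here; if Mosher analysis of 4 shows the R alcohol, N-tosyl-L-valine is used and nothing else changes.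

## Route

Step 1
Reactants: 1 pent-4-yn-1-ol
Product: 2 pent-4-ynal
Conditions: (COCl)2, DMSO, CH2Cl2, −78 °C; Et3N, −78 → 0 °C
Reagents that add atoms: none
Why: Swern oxidation stops at the aldehyde and leaves the terminal alkyne alone; the volatile product is washed, dried and used as its dichloromethane solution.

Step 2
Reactants: 2 pent-4-ynal; 3 1-methoxy-2-methyl-1-(trimethylsilyloxy)prop-1-ene
Product: 4 methyl (3S)-3-hydroxy-2,2-dimethylhept-6-ynoate
Conditions: N-tosyl-D-valine, BH3·THF (1 equiv each), CH2Cl2, 0 °C → rt; then 2 and 3, −78 °C; pH 7 buffer, then dilute HCl/THF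
Reagents that add atoms: none
Why: Kiyooka-type asymmetric Mukaiyama aldol; the oxazaborolidinone formed from the sulfonamido acid and borane binds the aldehyde and shields one face, so the ketene silyl acetal attacks the other and should set C3 as S, to be confirmed as the Mosher ester.

Step 3
Reactants: 4 methyl (3S)-3-hydroxy-2,2-dimethylhept-6-ynoate
Product: 5 methyl (3S)-3-[(tert-butyldimethylsilyl)oxy]-2,2-dimethylhept-6-ynoate
Conditions: TBSOTf, 2,6-lutidine, CH2Cl2, 0 °C
Reagents that add atoms: tert-butyldimethylsilyl trifluoromethanesulfonate, CC(C)(C)[Si](C)(C)OS(=O)(=O)C(F)(F)F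
Why: silyl triflate and lutidine silylate a hindered secondary alcohol next to a quaternary carbon; the ether blocks retro-aldol cleavage in the basic steps that follow.

Step 4
Reactants: 5 methyl (3S)-3-[(tert-butyldimethylsilyl)oxy]-2,2-dimethylhept-6-ynoate
Product: 7 (3S)-3-[(tert-butyldimethylsilyl)oxy]-2,2-dimethylhept-6-ynal, via aluminium hemiacetal 6 (not isolated)
Conditions: i-Bu2AlH (1.1 equiv), CH2Cl2, −78 °C; MeOH, then aq. KNaC4H4O6
Reagents that add atoms: none
Why: partial reduction of an ester with i-Bu2AlH; the tetrahedral aluminium hemiacetal of this α-quaternary ester should persist in the cold and release the aldehyde only on work-up, and the product has no α-hydrogen to epimerise or eliminate.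

Step 5
Reactants: 8 tert-butyl(but-3-yn-1-yloxy)dimethylsilane
Product: 11 (2E)-5-[(tert-butyldimethylsilyl)oxy]-3-methylpent-2-en-1-ol, via alkenyldimethylalane 9 (not isolated), via lithium alkenylaluminate 10 (not isolated)
Conditions: Me3Al (2 equiv), Cp2ZrCl2 (0.2 equiv), CH2Cl2, 0 °C → rt; evaporate; n-BuLi, hexane, 0 °C; (CH2O)n, THF, rt; aq. NH4Cl
Reagents that add atoms: trimethylaluminium, C[Al](C)C; paraformaldehyde (as formaldehyde), C=O
Why: Negishi zirconium-catalysed methylalumination adds methyl and aluminium syn across the terminal alkyne with methyl on the internal carbon, which fixes the E alkene; the aluminate is nucleophilic enough to capture formaldehyde with retention.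

Step 6
Reactants: 11 (2E)-5-[(tert-butyldimethylsilyl)oxy]-3-methylpent-2-en-1-ol
Product: 12 (2E)-5-[(tert-butyldimethylsilyl)oxy]-1-[(tert-butyldiphenylsilyl)oxy]-3-methylpent-2-ene
Conditions: TBDPSCl, imidazole, DMF, rt
Reagents that add atoms: tert-butyl(chloro)diphenylsilane, CC(C)(C)[Si](Cl)(c1ccccc1)c1ccccc1
Why: standard imidazole-promoted silylation of a primary allylic alcohol; the TBDPS ether is chosen because it outlasts the acid used in step 7.

Step 7
Reactants: 12 (2E)-5-[(tert-butyldimethylsilyl)oxy]-1-[(tert-butyldiphenylsilyl)oxy]-3-methylpent-2-ene
Product: 13 (3E)-5-[(tert-butyldiphenylsilyl)oxy]-3-methylpent-3-en-1-ol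
Conditions: camphorsulfonic acid (0.1 equiv), MeOH/CH2Cl2, 0 °C
Reagents that add atoms: none
Why: acid-catalysed methanolysis removes a primary TBS ether far faster than the bulkier TBDPS ether, which frees only the homoallylic hydroxyl.

Step 8
Reactants: 13 (3E)-5-[(tert-butyldiphenylsilyl)oxy]-3-methylpent-3-en-1-ol
Product: 14 5-{[(3E)-5-[(tert-butyldiphenylsilyl)oxy]-3-methylpent-3-en-1-yl]sulfanyl}-1-phenyl-1H-tetrazole
Conditions: 1-phenyl-1H-tetrazole-5-thiol, PPh3, DIAD, THF, 0 °C → rt
Reagents that add atoms: 1-phenyl-1H-tetrazole-5-thiol, Sc1nnnn1-c1ccccc1
Why: Mitsunobu thioetherification of an unhindered primary alcohol with an acidic heteroaryl thiol, the usual entry to Julia–Kocienski sulfones.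

Step 9
Reactants: 14 5-{[(3E)-5-[(tert-butyldiphenylsilyl)oxy]-3-methylpent-3-en-1-yl]sulfanyl}-1-phenyl-1H-tetrazole
Product: 15 5-{[(3E)-5-[(tert-butyldiphenylsilyl)oxy]-3-methylpent-3-en-1-yl]sulfonyl}-1-phenyl-1H-tetrazole
Conditions: (NH4)6Mo7O24·4H2O (0.1 equiv), 30% H2O2, EtOH, 0 °C → rt
Reagents that add atoms: hydrogen peroxide, OO
Why: molybdate-catalysed peroxide oxidation converts the sulfide to the sulfone; the trisubstituted alkene has no free allylic hydroxyl to direct epoxidation and should be left intact.

Step 10
Reactants: 15 5-{[(3E)-5-[(tert-butyldiphenylsilyl)oxy]-3-methylpent-3-en-1-yl]sulfonyl}-1-phenyl-1H-tetrazole; 7 (3S)-3-[(tert-butyldimethylsilyl)oxy]-2,2-dimethylhept-6-ynal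
Product: 17 (2E,5E,8S)-8-[(tert-butyldimethylsilyl)oxy]-1-[(tert-butyldiphenylsilyl)oxy]-3,7,7-trimethyldodeca-2,5-dien-11-yne, via potassium sulfonyl carbanion 16 (not isolated)
Conditions: KN(SiMe3)2, DME, −60 °C, 30 min; then 7, −60 °C → rt
Reagents that add atoms: none
Why: Julia–Kocienski olefination; the metallated tetrazolyl sulfone adds to the non-enolisable neopentyl aldehyde, and Smiles rearrangement with loss of sulfur dioxide and the tetrazolone gives the alkene, the potassium counter-ion, DME and the bulky aldehyde favouring E; premetallation keeps the amide base away from the alkyne C–H.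

Step 11
Reactants: 17 (2E,5E,8S)-8-[(tert-butyldimethylsilyl)oxy]-1-[(tert-butyldiphenylsilyl)oxy]-3,7,7-trimethyldodeca-2,5-dien-11-yne
Product: 18 tert-butyl{[(1S,3R)-3-[(3E)-5-[(tert-butyldiphenylsilyl)oxy]-3-methylpent-3-en-1-yl]-2,2-dimethyl-4-methylidenecyclohexyl]oxy}dimethylsilane
Conditions: Pd2(dba)3·CHCl3 (5 mol%), P(o-tol)3 (20 mol%), AcOH (2 equiv), Et3SiH (10 equiv), toluene, 25 → 60 °C
Reagents that add atoms: none
Why: Zerovalent palladium and acetic acid give a divalent palladium hydride acetate, which adds across the terminal alkyne with hydrogen on the terminal carbon and palladium on the internal carbon C11. The alkenyl–palladium bond then inserts the E alkene, C11 bonding to C6 (the alkene carbon next to the quaternary carbon) in a 6-exo-trig carbopalladation that closes the six-membered carbocycle and leaves palladium on the exocyclic carbon. Et3SiH exchanges hydride for acetate on palladium, and C–H reductive elimination releases 18 and zerovalent palladium. The closest known reaction type is the palladium-catalysed reductive cyclization of 1,6- and 1,7-enynes with a carboxylic acid and a silane to 1-methylidene-2-alkylcycloalkanes. The new ring stereocentre C3 is controlled by the silyloxy-bearing carbon: in a chair-like insertion transition state the OTBS group and the reacting alkene both lie equatorial, which places them 1,3-cis. The step needs the alkyne to be hydropalladated in preference to either alkene, which the much higher reactivity of a terminal alkyne should secure, and needs silane capture to outrun β-hydride loss towards the doubly allylic methylene, which the large excess of silane and the bulky phosphine are meant to secure. Ring closure should be favoured over plain alkyne reduction by the gem-dimethyl and silyloxy substituents on the tether, and the allylic silyl ether, unlike an allylic aryl ether, is not ionised by zerovalent palladium.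

Step 12
Reactants: 18 tert-butyl{[(1S,3R)-3-[(3E)-5-[(tert-butyldiphenylsilyl)oxy]-3-methylpent-3-en-1-yl]-2,2-dimethyl-4-methylidenecyclohexyl]oxy}dimethylsilane
Product: 19 (1S,3R)-3-[(3E)-5-hydroxy-3-methylpent-3-en-1-yl]-2,2-dimethyl-4-methylidenecyclohexan-1-ol
Conditions: Bu4NF (5 equiv), THF, rt → 50 °C
Reagents that add atoms: none
Why: fluoride cleaves both silyl ethers in one operation; the basic, non-acidic medium leaves the methylidene in place and neither stereocentre can epimerise.

Step 13
Reactants: 20 1-(2-hydroxy-6-methylphenyl)ethan-1-one
Product: 21 4-hydroxy-5-methyl-2H-chromen-2-one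
Conditions: NaH (4 equiv), (EtO)2CO, toluene, 110 °C; aq. HCl
Reagents that add atoms: diethyl carbonate, CCOC(=O)OCC
Why: classical 4-hydroxycoumarin synthesis; Claisen-type acylation of the methyl ketone enolate by the carbonate and lactonisation through the phenoxide, with the product held as its stabilised enolate until acidification.

Step 14
Reactants: 19 (1S,3R)-3-[(3E)-5-hydroxy-3-methylpent-3-en-1-yl]-2,2-dimethyl-4-methylidenecyclohexan-1-ol; 21 4-hydroxy-5-methyl-2H-chromen-2-one
Product: 22 4-{[(2E)-5-[(1R,3S)-3-hydroxy-2,2-dimethyl-6-methylidenecyclohexyl]-3-methylpent-2-en-1-yl]oxy}-5-methyl-2H-chromen-2-one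
Conditions: PPh3, DIAD, THF, 0 °C → rt
Reagents that add atoms: none
Why: Mitsunobu etherification; the acidic vinylogous acid 21 is a competent pronucleophile and should displace the oxyphosphonium of the primary allylic alcohol on O4, while the secondary hydroxyl flanked by the quaternary carbon is too hindered to be activated, and the neutral room-temperature conditions spare the methylidene and the allyl ether product.

## Compound list

1 | pent-4-yn-1-ol | C#CCCCO | starting material
2 | pent-4-ynal | C#CCCC=O | intermediate
3 | 1-methoxy-2-methyl-1-(trimethylsilyloxy)prop-1-ene | COC(O[Si](C)(C)C)=C(C)C | starting material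
4 | methyl (3S)-3-hydroxy-2,2-dimethylhept-6-ynoate | C#CCC[C@H](O)C(C)(C)C(=O)OC | intermediate
5 | methyl (3S)-3-[(tert-butyldimethylsilyl)oxy]-2,2-dimethylhept-6-ynoate | C#CCC[C@H](O[Si](C)(C)C(C)(C)C)C(C)(C)C(=O)OC | intermediate
6 | diisobutylaluminium hemiacetal of 5 (O-aluminated methyl hemiacetal of 7) | C#CCC[C@H](O[Si](C)(C)C(C)(C)C)C(C)(C)C(OC)O[Al](CC(C)C)CC(C)C | intermediate (not isolated)
7 | (3S)-3-[(tert-butyldimethylsilyl)oxy]-2,2-dimethylhept-6-ynal | C#CCC[C@H](O[Si](C)(C)C(C)(C)C)C(C)(C)C=O | intermediate
8 | tert-butyl(but-3-yn-1-yloxy)dimethylsilane | C#CCCO[Si](C)(C)C(C)(C)C | starting material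
9 | [(1E)-4-[(tert-butyldimethylsilyl)oxy]-2-methylbut-1-en-1-yl]dimethylalumane | C[Al](C)/C=C(\C)CCO[Si](C)(C)C(C)(C)C | intermediate (not isolated)
10 | lithium butyl[(1E)-4-[(tert-butyldimethylsilyl)oxy]-2-methylbut-1-en-1-yl]dimethylaluminate | [Li+].CCCC[Al-](C)(C)/C=C(\C)CCO[Si](C)(C)C(C)(C)C | intermediate (not isolated)
11 | (2E)-5-[(tert-butyldimethylsilyl)oxy]-3-methylpent-2-en-1-ol | CC(C)(C)[Si](C)(C)OCC/C(C)=C/CO | intermediate
12 | (2E)-5-[(tert-butyldimethylsilyl)oxy]-1-[(tert-butyldiphenylsilyl)oxy]-3-methylpent-2-ene | CC(C)(C)[Si](C)(C)OCC/C(C)=C/CO[Si](c1ccccc1)(c1ccccc1)C(C)(C)C | intermediate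
13 | (3E)-5-[(tert-butyldiphenylsilyl)oxy]-3-methylpent-3-en-1-ol | OCC/C(C)=C/CO[Si](c1ccccc1)(c1ccccc1)C(C)(C)C | intermediate
14 | 5-{[(3E)-5-[(tert-butyldiphenylsilyl)oxy]-3-methylpent-3-en-1-yl]sulfanyl}-1-phenyl-1H-tetrazole | c1ccccc1-n1nnnc1SCC/C(C)=C/CO[Si](c1ccccc1)(c1ccccc1)C(C)(C)C | intermediate
15 | 5-{[(3E)-5-[(tert-butyldiphenylsilyl)oxy]-3-methylpent-3-en-1-yl]sulfonyl}-1-phenyl-1H-tetrazole | O=S(=O)(CC/C(C)=C/CO[Si](c1ccccc1)(c1ccccc1)C(C)(C)C)c1nnnn1-c1ccccc1 | intermediate
16 | potassium salt of 15 metallated at the carbon next to sulfur | [K+].O=S(=O)([CH-]C/C(C)=C/CO[Si](c1ccccc1)(c1ccccc1)C(C)(C)C)c1nnnn1-c1ccccc1 | intermediate (not isolated)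
17 | (2E,5E,8S)-8-[(tert-butyldimethylsilyl)oxy]-1-[(tert-butyldiphenylsilyl)oxy]-3,7,7-trimethyldodeca-2,5-dien-11-yne | C#CCC[C@H](O[Si](C)(C)C(C)(C)C)C(C)(C)/C=C/C/C(C)=C/CO[Si](c1ccccc1)(c1ccccc1)C(C)(C)C | intermediate
18 | tert-butyl{[(1S,3R)-3-[(3E)-5-[(tert-butyldiphenylsilyl)oxy]-3-methylpent-3-en-1-yl]-2,2-dimethyl-4-methylidenecyclohexyl]oxy}dimethylsilane | C=C1CC[C@H](O[Si](C)(C)C(C)(C)C)C(C)(C)[C@@H]1CC/C(C)=C/CO[Si](c1ccccc1)(c1ccccc1)C(C)(C)C | intermediate
19 | (1S,3R)-3-[(3E)-5-hydroxy-3-methylpent-3-en-1-yl]-2,2-dimethyl-4-methylidenecyclohexan-1-ol | C=C1CC[C@H](O)C(C)(C)[C@@H]1CC/C(C)=C/CO | intermediate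
20 | 1-(2-hydroxy-6-methylphenyl)ethan-1-one | CC(=O)c1c(C)cccc1O | starting material
21 | 4-hydroxy-5-methyl-2H-chromen-2-one | Cc1cccc2oc(=O)cc(O)c12 | intermediate
22 | 4-{[(2E)-5-[(1R,3S)-3-hydroxy-2,2-dimethyl-6-methylidenecyclohexyl]-3-methylpent-2-en-1-yl]oxy}-5-methyl-2H-chromen-2-one | C=C1CC[C@H](O)C(C)(C)[C@@H]1CC/C(C)=C/COc1cc(=O)oc2cccc(C)c12 | target

## Step count and risks

Total: 14 steps. Longest linear sequence: 9 steps (8 through steps 5, 6, 7, 8, 9, 10, 11, 12 and 14). The branch from 1 contributes 4 steps before the union in step 10, and step 13 stands alone.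

**Step 11 (key step).**
- What may go wrong: insertion into the neopentyl 1,2-disubstituted alkene may be slow, so that plain reduction or oligomerisation of the alkyne takes over. β-Hydride loss from the alkylpalladium towards the doubly allylic methylene may give dienes. The palladium hydride may migrate the skipped diene. Facial selectivity at the alkene may be poor, so the 1,3-trans ring isomer forms as well.
- Fallback: from 17, a tin-mediated radical cyclization. Bu3SnH is added slowly with AIBN in benzene at 80 °C. The stannyl radical adds reversibly to the alkyne terminus, the alkenyl radical closes 6-exo onto the alkene and the resulting radical is reduced, giving the C-stannylated methylidenecyclohexane F1. Protodestannylation on moist silica gel in CH2Cl2 returns to the route at 18.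

**Step 2.**
- What may go wrong: enantioselectivity may be incomplete with a small unbranched aldehyde, the sense of induction may be opposite to that assumed, and the volatile aldehyde may be lost.
- Fallback: from 2, reagent-controlled prenylboration. The enantiomer of diisopinocampheyl(3-methylbut-2-enyl)borane that delivers the S carbinol is used in Et2O at −78 °C with oxidative work-up, giving (4S)-3,3-dimethyloct-1-en-7-yn-4-ol F2. Silylation with TBSOTf and 2,6-lutidine gives its TBS ether F3. Oxidative cleavage of the vinyl group (OsO4 cat., NaIO4, 2,6-lutidine, dioxane/water) returns to the route at 7 and bypasses 4 and 5.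

**Step 4.**
- What may go wrong: over-reduction to the primary alcohol once the hemiacetal collapses, or stalled conversion at the hindered ester.
- Fallback: from 5, complete reduction with LiAlH4 in Et2O at 0 °C to (3S)-3-[(tert-butyldimethylsilyl)oxy]-2,2-dimethylhept-6-yn-1-ol F4. Oxidation with Dess–Martin periodinane (NaHCO3, CH2Cl2) returns to the route at 7.

**Step 10.**
- What may go wrong: slow addition of the sulfonyl carbanion to the neopentyl aldehyde, self-condensation of the metallated sulfone, and erosion of alkene geometry.
- Fallback: from 13, a Wittig route. Iodination (I2, PPh3, imidazole) gives the homoallylic iodide F5. Heating with PPh3 in MeCN gives the phosphonium iodide F6. The ylide from NaN(SiMe3)2 in THF at −78 °C is condensed with 7 to give the (5Z)-isomer of the enyne F7. F7 is submitted to the conditions of step 11. The alkene geometry is lost when that carbon becomes a methylene, so the sequence returns to the route at 18. Whether the Z alkene inserts as readily is untested.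

**Step 14.**
- What may go wrong: ambident reactivity of 21 (alkylation at C3 or at the lactone carbonyl oxygen), reduced reactivity of O4 next to the peri methyl group, and allylic transposition.
- Fallback: from 19, the pyranone is built on the preformed ester. Mitsunobu esterification of the primary allylic hydroxyl with 2-hydroxy-6-methylbenzoic acid (PPh3, DIAD, THF) gives the terpenyl 6-methylsalicylate F8. Heating F8 with the ylide A8 in toluene adds the phenol to the cumulene and closes the ring by intramolecular olefination of the ester carbonyl, returning to the route at 22.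

## Further compounds

F1 | step 11 | 18 carrying a tributylstannyl group on the methylidene carbon (either alkene geometry; ring stereocentres as in 18) | CCCC[Sn](CCCC)(CCCC)C=C1CC[C@H](O[Si](C)(C)C(C)(C)C)C(C)(C)[C@@H]1CC/C(C)=C/CO[Si](c1ccccc1)(c1ccccc1)C(C)(C)C
F2 | step 2 | (4S)-3,3-dimethyloct-1-en-7-yn-4-ol | C#CCC[C@H](O)C(C)(C)C=C
F3 | step 2 | tert-butyl{[(4S)-3,3-dimethyloct-1-en-7-yn-4-yl]oxy}dimethylsilane | C#CCC[C@H](O[Si](C)(C)C(C)(C)C)C(C)(C)C=C
F4 | step 4 | (3S)-3-[(tert-butyldimethylsilyl)oxy]-2,2-dimethylhept-6-yn-1-ol | C#CCC[C@H](O[Si](C)(C)C(C)(C)C)C(C)(C)CO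
F5 | step 10 | tert-butyl{[(2E)-5-iodo-3-methylpent-2-en-1-yl]oxy}diphenylsilane | ICC/C(C)=C/CO[Si](c1ccccc1)(c1ccccc1)C(C)(C)C
F6 | step 10 | {(3E)-5-[(tert-butyldiphenylsilyl)oxy]-3-methylpent-3-en-1-yl}triphenylphosphonium iodide | [I-].c1ccccc1[P+](c1ccccc1)(c1ccccc1)CC/C(C)=C/CO[Si](c1ccccc1)(c1ccccc1)C(C)(C)C
F7 | step 10 | (2E,5Z,8S)-8-[(tert-butyldimethylsilyl)oxy]-1-[(tert-butyldiphenylsilyl)oxy]-3,7,7-trimethyldodeca-2,5-dien-11-yne | C#CCC[C@H](O[Si](C)(C)C(C)(C)C)C(C)(C)/C=C\C/C(C)=C/CO[Si](c1ccccc1)(c1ccccc1)C(C)(C)C
F8 | step 14 | (2E)-5-[(1R,3S)-3-hydroxy-2,2-dimethyl-6-methylidenecyclohexyl]-3-methylpent-2-en-1-yl 2-hydroxy-6-methylbenzoate | C=C1CC[C@H](O)C(C)(C)[C@@H]1CC/C(C)=C/COC(=O)c1c(C)cccc1O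
A1 | alternative 1 | (1S,5S)-verbenone, (1S,5S)-4,6,6-trimethylbicyclo[3.1.1]hept-3-en-2-one | CC1=CC(=O)[C@H]2C[C@@H]1C2(C)C
A2 | alternative 1 | chrysanthenone, (1R,5S)-2,7,7-trimethylbicyclo[3.1.1]hept-2-en-6-one | CC1=CC[C@@H]2C(=O)[C@H]1C2(C)C
A3 | alternative 1 | 2,8,8-trimethyl-6-oxabicyclo[3.2.1]oct-2-en-7-one (enantiomer shown) | CC1=CC[C@@H]2OC(=O)[C@H]1C2(C)C
A4 | alternative 2 | 4-methylpenta-1,3-diene | C=CC=C(C)C
A5 | alternative 2 | ethyl buta-2,3-dienoate | C=C=CC(=O)OCC
A6 | alternative 2 | ethyl 2,2-dimethyl-6-methylidenecyclohex-3-ene-1-carboxylate (enantiomer shown) | C=C1CC=CC(C)(C)[C@@H]1C(=O)OCC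
A7 | alternative 3 | (2E)-5-[(1R,3S)-3-[(tert-butyldimethylsilyl)oxy]-2,2-dimethyl-6-methylidenecyclohexyl]-3-methylpent-2-en-1-yl 2-hydroxy-6-methylbenzoate | C=C1CC[C@H](O[Si](C)(C)C(C)(C)C)C(C)(C)[C@@H]1CC/C(C)=C/COC(=O)c1c(C)cccc1O
A8 | alternative 3 | (triphenylphosphoranylidene)ketene | O=C=C=P(c1ccccc1)(c1ccccc1)c1ccccc1
A9 | alternative 3 | tert-butyldimethylsilyl ether of 22 | C=C1CC[C@H](O[Si](C)(C)C(C)(C)C)C(C)(C)[C@@H]1CC/C(C)=C/COc1cc(=O)oc2cccc(C)c12
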